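The side chain is cut between C5′ and C6′ (chain carbons counted outward from the phthalide stereocentre C3), in the middle of the heteroatom-free polymethylene tether that links the 5,7-dimethoxyphthalide ring to the C13′ methyl ketone. The key step exploits exactly this feature. C5′ is carried as the terminal carbon of a C4′=C5′ alkene on the finished (S)-phthalide. C6′ is carried as a primary iodide, born 1,8 to the ketone by ring-opening of 1-methylcyclooctanol. One nickel-hydride-catalysed anti-Markovnikov hydroalkylation joins the two halves and should give the target directly, with lactone, ketone and stereocentre unprotected.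

Key step: step 7

Remark: the stereocentre at C3 of the phthalide is read from the SMILES as (S). Primed numbers C1′–C14′ denote side-chain carbons counted outward from C3 (C13′ is the ketone carbon).

Step 1
Reactants: 1 5-bromopent-1-ene; 2 3,5-dimethoxybenzonitrile
Product: 5 1-(3,5-dimethoxyphenyl)hex-5-en-1-one, via pent-4-enylmagnesium bromide 3 (not isolated), via N-bromomagnesio ketimine 4 (not isolated)
Conditions: Mg, THF, 40 °C; then 2, CuBr (2 mol %), THF, reflux; then 2 M aq. HCl, rt
Reagents that add atoms: water, O
Why: Grignard–nitrile ketone synthesis, in which addition of the primary alkylmagnesium bromide stops at the N-magnesio ketimine, so that acidic hydrolysis should release the aryl ketone without over-addition.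

Step 2
Reactants: 5 1-(3,5-dimethoxyphenyl)hex-5-en-1-one
Product: 6 (S)-1-(3,5-dimethoxyphenyl)hex-5-en-1-ol
Conditions: RuCl[(S,S)-TsDPEN](p-cymene) (1 mol %), HCO2H/Et3N (5:2), 30 °C
Reagents that add atoms: none
Why: Noyori asymmetric transfer hydrogenation, in which the (S,S)-TsDPEN–Ru hydride attacks the ketone face fixed by the CH/π contact between the aryl group and the η6-arene, which for aryl n-alkyl ketones should give the (S)-carbinol and leave the terminal alkene untouched.

Step 3
Reactants: 6 (S)-1-(3,5-dimethoxyphenyl)hex-5-en-1-ol
Product: 7 (S)-1-(2-bromo-3,5-dimethoxyphenyl)hex-5-en-1-ol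
Conditions: NBS (1.0 equiv), MeCN, 0 °C, dark
Reagents that add atoms: N-bromosuccinimide, O=C1CCC(=O)N1Br
Why: Electrophilic aromatic bromination of the doubly activated ring should occur at C2 (para to one methoxy, ortho to the other, less hindered than the site between the two methoxy groups) and be much faster than attack of NBS on the isolated terminal alkene.

Step 4
Reactants: 7 (S)-1-(2-bromo-3,5-dimethoxyphenyl)hex-5-en-1-ol
Product: 8 (S)-5,7-dimethoxy-3-(pent-4-en-1-yl)-2-benzofuran-1(3H)-one
Conditions: Pd(OAc)2 (5 mol %), Xantphos (6 mol %), Et3N, CO (1 atm), toluene, 100 °C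
Reagents that add atoms: carbon monoxide, [C-]#[O+]
Why: Palladium-catalysed carbonylative lactonisation, in which oxidative addition into C–Br, CO insertion and capture of the acyl-palladium by the neighbouring benzylic hydroxyl close the five-membered lactone without touching the C–O stereocentre, which stays (S).

Step 5
Reactants: 9 cyclooctanone
Product: 10 1-methylcyclooctan-1-ol
Conditions: MeMgBr, Et2O, 0 °C to rt; then sat. aq. NH4Cl
Reagents that add atoms: methylmagnesium bromide, C[Mg]Br
Why: Grignard 1,2-addition of methylmagnesium bromide to the ketone should give the tertiary cycloalkanol.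

Step 6
Reactants: 10 1-methylcyclooctan-1-ol
Product: 12 9-iodononan-2-one, via 1-methylcyclooctyl hypoiodite 11 (not isolated)
Conditions: PhI(OAc)2, I2, CH2Cl2, visible light, rt
Reagents that add atoms: iodine, II
Why: Suárez hypoiodite fragmentation, in which light homolyses the tertiary O–I bond, the alkoxyl radical undergoes β-scission of a ring C–C bond (relief of cyclooctane strain, giving a methyl ketone and a primary radical) and iodine traps the radical as the ω-iodo ketone.

Step 7
Reactants: 8 (S)-5,7-dimethoxy-3-(pent-4-en-1-yl)-2-benzofuran-1(3H)-one; 12 9-iodononan-2-one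
Product: 13 CJ-13,108, (S)-5,7-dimethoxy-3-(13-oxotetradecyl)-2-benzofuran-1(3H)-one
Conditions: NiBr2·diglyme (10 mol %), 4,4′-di-tert-butyl-2,2′-bipyridine (12 mol %), (EtO)2MeSiH, Na2CO3, DMA, rt; 12 in excess
Reagents that add atoms: none
Why: A Ni–H species formed from the nickel/bipyridine catalyst and the silane inserts the terminal C4′=C5′ alkene of 8 in the anti-Markovnikov sense to give a primary C5′–Ni alkyl, while iodide 12 is activated by single-electron transfer to the C6′ radical, which is captured at nickel; reductive elimination from the dialkylnickel(III) then forms the C5′–C6′ bond. The closest known reaction type is the nickel-hydride-catalysed reductive hydroalkylation of unactivated terminal alkenes with primary alkyl iodides. No ring is closed and no stereocentre is created; the C3 stereocentre lies four carbons from the reacting site and should not be touched. The step needs linear over branched regioselectivity, which the monosubstituted alkene and the preference of nickel for the primary position should secure. It also needs chemoselectivity for the alkene and the C–I bond over the C13′ ketone and the lactone carbonyl, neither of which should react with the unactivated hydrosilane under carbonate. The excess of 12 is meant to absorb its loss by hydrodehalogenation and homocoupling.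

Compound list
1 | 5-bromopent-1-ene | C=CCCCBr | starting material
2 | 3,5-dimethoxybenzonitrile | COc1cc(OC)cc(C#N)c1 | starting material
3 | pent-4-enylmagnesium bromide | C=CCCC[Mg]Br | intermediate
4 | N-bromomagnesio ketimine of 1-(3,5-dimethoxyphenyl)hex-5-en-1-one | COc1cc(OC)cc(c1)C(CCCC=C)=N[Mg]Br | intermediate
5 | 1-(3,5-dimethoxyphenyl)hex-5-en-1-one | COc1cc(OC)cc(c1)C(=O)CCCC=C | intermediate
6 | (S)-1-(3,5-dimethoxyphenyl)hex-5-en-1-ol | COc1cc(OC)cc(c1)[C@H](CCCC=C)O | intermediate
7 | (S)-1-(2-bromo-3,5-dimethoxyphenyl)hex-5-en-1-ol | COc1cc(OC)c(Br)c(c1)[C@H](CCCC=C)O | intermediate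
8 | (S)-5,7-dimethoxy-3-(pent-4-en-1-yl)-2-benzofuran-1(3H)-one | COc1cc(OC)c2c(c1)[C@H](CCCC=C)OC2=O | intermediate
9 | cyclooctanone | O=C1CCCCCCC1 | starting material
10 | 1-methylcyclooctan-1-ol | CC1(O)CCCCCCC1 | intermediate
11 | 1-methylcyclooctyl hypoiodite | CC1(OI)CCCCCCC1 | intermediate
12 | 9-iodononan-2-one | CC(=O)CCCCCCCI | intermediate
13 | CJ-13,108, (S)-5,7-dimethoxy-3-(13-oxotetradecyl)-2-benzofuran-1(3H)-one | COc1cc(OC)c2c(c1)[C@H](CCCCCCCCCCCCC(C)=O)OC2=O | target

Total step count: 7
Longest linear sequence: 5 steps (steps 1, 2, 3, 4 and 7)

Steps most likely to fail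

Step 7. The nickel hydride may walk along the tether before the C–C bond forms, which would give branched isomers, or the iodide may be reduced or homocoupled faster than it is cross-coupled. The fallback sets out from 8: hydroboration with 9-BBN-H (THF, rt) should place boron on C5′ and give the B-alkyl-9-borabicyclononane adduct F1. This is coupled in the same pot with iodide 12 under alkyl–alkyl Suzuki–Miyaura conditions (Pd(OAc)2, PCy3, K3PO4·H2O, THF, rt) and comes back to the route at 13.

Step 6. Transannular 1,5-hydrogen abstraction by the cyclooctyloxyl radical, or loss of the methyl group, may compete with ring-opening β-scission. The fallback sets out from 10 and cleaves the ring by an ionic sequence instead. Acid-catalysed dehydration (TsOH, toluene, reflux, water removal) should give 1-methylcyclooctene F2. Ozonolysis (O3, CH2Cl2, −78 °C; then Me2S) gives 8-oxononanal F3. Chemoselective reduction of the aldehyde (NaBH(OAc)3, benzene, reflux) gives 9-hydroxynonan-2-one F4. Appel iodination (I2, PPh3, imidazole, CH2Cl2) comes back to the route at 12.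

Step 3. NBS may engage the terminal alkene (bromoetherification by the free hydroxyl through 6-exo closure, or addition of bromine), or brominate the position between the two methoxy groups. The fallback sets out from Grignard reagent 3 and adds it to commercial 2-bromo-3,5-dimethoxybenzaldehyde (THF, −78 °C), so that bromine is in place before the alkene meets any electrophile. This gives racemic 1-(2-bromo-3,5-dimethoxyphenyl)hex-5-en-1-ol F5. Dess–Martin oxidation gives 1-(2-bromo-3,5-dimethoxyphenyl)hex-5-en-1-one F6. Corey–Bakshi–Shibata reduction ((R)-Me-CBS, catecholborane, toluene, −78 °C) should give the (S)-carbinol and comes back to the route at 7.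

Further compounds
F1 | step 7 | (S)-3-[5-(9-borabicyclo[3.3.1]nonan-9-yl)pentyl]-5,7-dimethoxy-2-benzofuran-1(3H)-one | COc1cc(OC)c2c(c1)[C@H](CCCCCB1C3CCCC1CCC3)OC2=O
F2 | step 6 | 1-methylcyclooctene | CC1=CCCCCCC1
F3 | step 6 | 8-oxononanal | CC(=O)CCCCCCC=O
F4 | step 6 | 9-hydroxynonan-2-one | CC(=O)CCCCCCCO
F5 | step 3 | rac-1-(2-bromo-3,5-dimethoxyphenyl)hex-5-en-1-ol | COc1cc(OC)c(Br)c(c1)C(O)CCCC=C
F6 | step 3 | 1-(2-bromo-3,5-dimethoxyphenyl)hex-5-en-1-one | COc1cc(OC)c(Br)c(c1)C(=O)CCCC=C
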